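**Assumption (one line):** The target has no stereocentre, because C11 carries two methyls. Its only stereo-elements are the two trisubstituted alkenes, which are both E in the SMILES, so "single enantiomer" is not an issue. Reagents are listed in each step and are not numbered.

## Retrosynthesis
1. Disconnect the aryl–O–CH2 ether (Mitsunobu). This gives the 4,5-dihydroxy-6-methoxyphthalide **7** and the diol (2E,6E)-3,7,11-trimethyldodeca-2,6-diene-1,11-diol **4**.
2. Disconnect the lactone of **7** back to an o-formyl benzoate **6** (NaBH4 reduction, then lactonisation). **6** comes from the ortho-formylation of commercial methyl 3-O-methylgallate **5**.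
3. Disconnect diol **4** back to farnesol **1**. The terminal alkene is differentiated by NBS/H2O, and the bromohydrin is then reduced to the tertiary alcohol.
4. The only ring formed is the γ-lactone, made late in the core branch. The arene is commercial and the chain is joined last.

## Forward synthesis

**Step 1**
Reactants: **1**, (2E,6E)-farnesol
Product: **2**, (2E,6E)-farnesyl acetate
Conditions: Ac2O, pyridine, DMAP (cat.), CH2Cl2, 0 °C → rt
Reagents that add atoms: acetic anhydride, CC(=O)OC(C)=O
Why: Simple O-acetylation. The acetate inductively deactivates the 2,3-alkene so that the next step can be selective for the terminal alkene. No stereocentre is involved and the E,E geometry is untouched.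

**Step 2**
Reactants: **2**
Product: **3**, (2E,6E)-10-bromo-11-hydroxy-3,7,11-trimethyldodeca-2,6-dienyl acetate, racemic at C10
Conditions: NBS (1.0 equiv), THF/H2O, 0 °C
Reagents that add atoms: N-bromosuccinimide, O=C1CCC(=O)N1Br; water, O
Why: Bromohydrin formation by NBS/H2O. The most electron-rich, least deactivated alkene is the terminal trisubstituted one, so Br adds at C10 and water at the tertiary C11. The C10 centre is racemic but is removed in Step 3.

**Step 3**
Reactants: **3**
Product: **4**, (2E,6E)-3,7,11-trimethyldodeca-2,6-diene-1,11-diol
Conditions: LiAlH4, THF, 0 °C → reflux; then Fieser work-up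
Reagents that add atoms: none (only H is delivered)
Why: LiAlH4 cleaves the acetate. The tertiary alkoxide closes to the 10,11-epoxide, and hydride opens it at the less hindered C10 to give the tertiary alcohol. C10 becomes CH2, so no stereocentre remains. The trisubstituted allylic alkenes are inert to LiAlH4.

**Step 4**
Reactants: **5**, methyl 3,4-dihydroxy-5-methoxybenzoate (methyl 3-O-methylgallate)
Product: **6**, methyl 2-formyl-3,4-dihydroxy-5-methoxybenzoate
Conditions: MgCl2, Et3N, (CH2O)n, MeCN, reflux; then 1 M HCl
Reagents that add atoms: paraformaldehyde, C=O (as (CH2O)n)
Why: Magnesium-phenoxide-directed ortho-formylation (Casnati–Skattebøl). The only free position ortho to a phenol is C2, between CO2Me and the 3-OH, so formylation is regiospecific there. This is the ortho position of the ester that must carry the future C3 carbon of the phthalide.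

**Step 5**
Reactants: **6**
Product: **7**, 4,5-dihydroxy-6-methoxyisobenzofuran-1(3H)-one
Conditions: NaBH4, THF/MeOH, 0 °C; then 1 M HCl, rt
Reagents that add atoms: none (the only other loss is MeOH)
Why: Chemoselective aldehyde reduction in the presence of the ester. The resulting o-hydroxymethyl benzoate lactonises spontaneously under acid, with loss of MeOH, to form the five-membered lactone ring. No stereocentre is formed.

**Step 6**
Reactants: **7** and **4**
Product: **8**, Farnesylemefuranone E
Conditions: PPh3, DIAD, THF, 0 °C → rt
Reagents that add atoms: none (PPh3 and DIAD are not incorporated; the chain comes from 4)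
Why: Mitsunobu etherification of the primary allylic alcohol of **4** by the most acidic phenol of **7**. That is the 5-OH, which is para to the lactone carbonyl-bearing carbon. The 4-OH is less acidic and is hindered by the peri CH2. The tertiary alcohol does not react. The SN2 attack at the primary carbon keeps both E alkenes, and the lactone is untouched.

**Checks**
- **Structure:** Product **8** has the phthalide ring, 6-OMe, 4-OH, and 5-O–CH2CH=C(Me)CH2CH2CH=C(Me)CH2CH2CH2C(Me)2OH with both alkenes E. This matches the target SMILES.
- **Atom balance:** **1** (C15H26O) → **2** (C17H28O2) → **3** (C17H29BrO3) → **4** (C15H28O2). **5** (C9H10O5) → **6** (C10H10O6) → **7** (C9H8O5). **7** + **4** − H2O = C24H36O6 = **8**.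
- **Functional-group survival:** Alkenes are untouched in Steps 3–6. The lactone is formed after the Mg/base step and survives the Mitsunobu step. The tertiary alcohol is inert throughout.
- **Stereochemistry:** The only stereo-elements are the E,E alkenes, which come from farnesol and are never scrambled. The racemic C10–Br centre is destroyed in Step 3.

## Compound list
1 | (2E,6E)-farnesol | CC(C)=CCC/C(C)=C/CC/C(C)=C/CO | starting material
2 | (2E,6E)-farnesyl acetate | CC(C)=CCC/C(C)=C/CC/C(C)=C/COC(C)=O | intermediate
3 | 10-bromo-11-hydroxy-farnesyl acetate (10,11-dihydro, racemic at C10) | CC(C)(O)C(Br)CC/C(C)=C/CC/C(C)=C/COC(C)=O | intermediate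
4 | (2E,6E)-3,7,11-trimethyldodeca-2,6-diene-1,11-diol | CC(C)(O)CCC/C(C)=C/CC/C(C)=C/CO | intermediate
5 | methyl 3,4-dihydroxy-5-methoxybenzoate | COC(=O)c1cc(O)c(O)c(OC)c1 | starting material
6 | methyl 2-formyl-3,4-dihydroxy-5-methoxybenzoate | COC(=O)c1cc(OC)c(O)c(O)c1C=O | intermediate
7 | 4,5-dihydroxy-6-methoxyisobenzofuran-1(3H)-one | COc1cc2c(c(O)c1O)COC2=O | intermediate
8 | Farnesylemefuranone E | COc1cc2c(c(O)c1OC/C=C(\C)CC/C=C(\C)CCCC(C)(C)O)COC2=O | target

## Totals
- Total steps: 6.
- Longest linear sequence: 4 steps (1 → 2 → 3 → 4 → 8). The core branch 5 → 6 → 7 → 8 is 3 steps.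

## Three steps most likely to fail
1. **Step 4 (formylation).** The site is hindered and sits on an ester-deactivated catechol. Fallback: change the approach to directed ortho-metalation. Use the 3-OMOM-4-OBn-5-OMe N,N-diethylbenzamide, lithiate between the two directing groups (s-BuLi/TMEDA, −78 °C), quench with (CH2O)n, then lactonise and deprotect.
2. **Step 6 (phenol regioselectivity).** Alkylation at the 4-OH instead of the 5-OH is the risk. Fallback: reorder the sequence. Alkylate the 4-OH of ester **5** first (it is the most acidic, para to CO2Me) with the allylic bromide of **4**, then carry out the formylation and reduction/lactonisation steps.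
3. **Step 3 (reductive opening).** Hydride opening of the hindered epoxide, or over-reduction, could fail. Fallback: use radical dehalogenation of bromohydrin **3** (Bu3SnH or (TMS)3SiH, AIBN, toluene), which keeps the tertiary OH. Then cleave the acetate with K2CO3/MeOH.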